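**Retrosynthetic overview**
- The target comes from a 3,4-epoxide: HCl opens it at C3 (trans-diaxial) and removes the side-chain acetonide; before that the C6 acetate and the two angelates (C5–O, C8–O) are put on an epoxy diol.
- The C7–C8 bond is made by a Nozaki–Hiyama–Kishi coupling of a ring alkenyl triflate with a side-chain aldehyde (from L-malic acid); the angelate donor is a separately made mixed anhydride.
- The only carbocycle is closed by an intramolecular aldol condensation of a 1,5-keto aldehyde to a 2-methylcyclohex-2-enone; Luche reduction and OH-directed epoxidation then set C5, C4 and C3.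
- The keto aldehyde comes from an Evans syn aldol (sets C1 and C6) of a pent-4-enoyl oxazolidinone with 2-ethylacrolein, followed by oxidative cleavage of both C=CH2 groups.
- Ring order: cyclohexenone first, then the temporary oxirane; the dioxolane is a protecting ring made in the side-chain branch.

Notation (one line): "angelate/angeloyl" = (2Z)-2-methylbut-2-enoate/-enoyl; C1–C11 in the comments are target locants: ring C1 (bears the side chain), C2, C3 (Cl), C4 (CH3, OH), C5 (angelate), C6 (acetate); side chain C7(=CH2), C8 (angelate), C9, C10 (OH), C11 (OH).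

**Branch A – ring core**

Step 1
Reactants: 1 butanal
Product: 2 2-methylidenebutanal (2-ethylacrolein)
Conditions: 37% aq. CH2O, pyrrolidine (10 mol %), EtCO2H (10 mol %), i-PrOH, 45 °C
Reagents that add atoms: formaldehyde, C=O
Why: Organocatalytic Mannich-type α-methylenation (enamine adds to the formaldehyde iminium, then the amine is eliminated) gives the 2-substituted acrolein; no stereocentre is formed.

Step 2
Reactants: 3 (4R)-4-benzyl-1,3-oxazolidin-2-one; 4 pent-4-enoyl chloride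
Product: 6 (4R)-4-benzyl-3-(pent-4-enoyl)-1,3-oxazolidin-2-one, via lithium oxazolidinide 5 (not isolated)
Conditions: n-BuLi, THF, −78 °C; then 4, −78 → 0 °C
Reagents that add atoms: none
Why: N-acylation of the lithiated Evans auxiliary by the acid chloride; the auxiliary stereocentre is not touched.

Step 3
Reactants: 6 (4R)-4-benzyl-3-(pent-4-enoyl)-1,3-oxazolidin-2-one; 2 2-methylidenebutanal
Product: 8 (4R)-4-benzyl-3-[(2R,3R)-3-hydroxy-4-methylidene-2-(prop-2-en-1-yl)hexanoyl]-1,3-oxazolidin-2-one, via boron enolate 7 (not isolated)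
Conditions: Bu2BOTf, i-Pr2NEt, CH2Cl2, −78 → 0 °C; then 2, −78 → 0 °C; pH 7 buffer, MeOH, H2O2, 0 °C
Reagents that add atoms: none
Why: Evans syn aldol: the (Z)-boron enolate reacts through a chair Zimmerman–Traxler transition state on the face away from the benzyl group, giving the 2,3-syn (2R,3R) adduct and so fixing C1 and C6 of the target.

Step 4
Reactants: 8 (4R)-4-benzyl-3-[(2R,3R)-3-hydroxy-4-methylidene-2-(prop-2-en-1-yl)hexanoyl]-1,3-oxazolidin-2-one
Product: 9 (2R,3R)-3-hydroxy-N-methoxy-N-methyl-4-methylidene-2-(prop-2-en-1-yl)hexanamide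
Conditions: MeNHOMe·HCl, AlMe3, CH2Cl2, −20 → 0 °C
Reagents that add atoms: N,O-dimethylhydroxylamine hydrochloride, CNOC.Cl
Why: Aluminium-amide transamidation (Weinreb amide formation), assisted by the free β-hydroxyl, removes the auxiliary without touching the two stereocentres.

Step 5
Reactants: 9 (2R,3R)-3-hydroxy-N-methoxy-N-methyl-4-methylidene-2-(prop-2-en-1-yl)hexanamide
Product: 10 (2R,3R)-N-methoxy-N-methyl-4-methylidene-2-(prop-2-en-1-yl)-3-[(triethylsilyl)oxy]hexanamide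
Conditions: Et3SiOTf, 2,6-lutidine, CH2Cl2, −78 → 0 °C
Reagents that add atoms: triethylsilyl trifluoromethanesulfonate, CC[Si](CC)(CC)OS(=O)(=O)C(F)(F)F
Why: Silylation of the secondary alcohol masks the future C6 hydroxyl through the basic and oxidative steps and can later be removed under mild fluoride conditions.

Step 6
Reactants: 10 (2R,3R)-N-methoxy-N-methyl-4-methylidene-2-(prop-2-en-1-yl)-3-[(triethylsilyl)oxy]hexanamide
Product: 11 (3R,4R)-5-methylidene-3-(prop-2-en-1-yl)-4-[(triethylsilyl)oxy]heptan-2-one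
Conditions: MeMgBr, THF, 0 °C
Reagents that add atoms: methylmagnesium bromide, C[Mg]Br
Why: Weinreb ketone synthesis: the chelated tetrahedral intermediate stops at mono-addition and the α-stereocentre is not enolised.

Step 7
Reactants: 11 (3R,4R)-5-methylidene-3-(prop-2-en-1-yl)-4-[(triethylsilyl)oxy]heptan-2-one
Product: 13 (3R,4R)-5-methylidene-3-(prop-2-en-1-yl)-4-[(triethylsilyl)oxy]hept-1-en-2-yl trifluoromethanesulfonate, via potassium enolate 12 (not isolated)
Conditions: KN(SiMe3)2, THF, −78 °C (ketone added to base); then PhNTf2, −78 → 0 °C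
Reagents that add atoms: N-phenylbis(trifluoromethanesulfonimide), O=S(=O)(N(c1ccccc1)S(=O)(=O)C(F)(F)F)C(F)(F)F
Why: Kinetic deprotonation at the methyl group and O-triflation give the 1,1-disubstituted enol triflate (the C7=CH2 unit); the hindered C1–H is not removed, so there is no epimerisation or β-elimination.

Step 8
Reactants: 13 (3R,4R)-5-methylidene-3-(prop-2-en-1-yl)-4-[(triethylsilyl)oxy]hept-1-en-2-yl trifluoromethanesulfonate
Product: 14 (3R,4R)-5-oxo-3-(2-oxoethyl)-4-[(triethylsilyl)oxy]hept-1-en-2-yl trifluoromethanesulfonate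
Conditions: OsO4 (2 mol %), NaIO4, 2,6-lutidine, dioxane/H2O (3:1), rt
Reagents that add atoms: osmium tetroxide, O=[Os](=O)(=O)=O; sodium periodate, [Na+].[O-]I(=O)(=O)=O
Why: Lemieux–Johnson oxidative cleavage turns the two electron-rich C=CH2 groups into the aldehyde and the ethyl ketone, while the electron-poor enol triflate is not attacked by the electrophilic oxidant.

Step 9
Reactants: 14 (3R,4R)-5-oxo-3-(2-oxoethyl)-4-[(triethylsilyl)oxy]hept-1-en-2-yl trifluoromethanesulfonate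
Product: 15 1-[(1R,2R)-4-methyl-3-oxo-2-[(triethylsilyl)oxy]cyclohex-4-en-1-yl]ethenyl trifluoromethanesulfonate
Conditions: Bn2NH·CF3CO2H (20 mol %), benzene, 50 °C
Reagents that add atoms: none
Why: Intramolecular aldol condensation (6-enolendo): only the ethyl-ketone CH2/aldehyde pairing gives an unstrained ring, so the 2-methylcyclohex-2-enone forms; C1 has no adjacent carbonyl and cannot epimerise, and the mild ammonium salt is chosen to leave the α-silyloxy centre C6 intact.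

Step 10
Reactants: 15 1-[(1R,2R)-4-methyl-3-oxo-2-[(triethylsilyl)oxy]cyclohex-4-en-1-yl]ethenyl trifluoromethanesulfonate
Product: 16 1-[(1R,2R,3S)-3-hydroxy-4-methyl-2-[(triethylsilyl)oxy]cyclohex-4-en-1-yl]ethenyl trifluoromethanesulfonate
Conditions: NaBH4, CeCl3·7H2O, MeOH, −78 °C
Reagents that add atoms: none
Why: Luche 1,2-reduction: hydride adds axially, anti to the pseudo-axial C6 silyloxy group (Felkin–Anh), giving the equatorial C5 alcohol cis to both the C6 oxygen and the C1 substituent.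

Step 11
Reactants: 16 1-[(1R,2R,3S)-3-hydroxy-4-methyl-2-[(triethylsilyl)oxy]cyclohex-4-en-1-yl]ethenyl trifluoromethanesulfonate
Product: 17 1-[(1R,2R,3R,4R,6S)-2-hydroxy-1-methyl-3-[(triethylsilyl)oxy]-7-oxabicyclo[4.1.0]heptan-4-yl]ethenyl trifluoromethanesulfonate
Conditions: VO(acac)2 (5 mol %), t-BuOOH (decane solution), CH2Cl2, 0 °C → rt
Reagents that add atoms: tert-butyl hydroperoxide, CC(C)(C)OO
Why: Hydroxyl-directed vanadium-catalysed epoxidation delivers oxygen to the trisubstituted alkene on the face of the allylic C5 hydroxyl (cis-epoxy alcohol), setting C4 and the precursor configuration at C3; the enol triflate is inert.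

**Branch B – side-chain aldehyde**

Step 12
Reactants: 18 (2S)-2-hydroxybutanedioic acid (L-malic acid)
Product: 19 2-[(4S)-2,2-dimethyl-5-oxo-1,3-dioxolan-4-yl]acetic acid
Conditions: Me2C(OMe)2, TsOH (cat.), rt
Reagents that add atoms: 2,2-dimethoxypropane, COC(C)(C)OC
Why: Acid-catalysed acetalisation ties the α-hydroxy acid into the five-membered dioxolanone and leaves the distal carboxyl free; the stereocentre is not involved.

Step 13
Reactants: 19 2-[(4S)-2,2-dimethyl-5-oxo-1,3-dioxolan-4-yl]acetic acid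
Product: 21 (3S)-3-hydroxyoxolan-2-one, via hydroxyethyl dioxolanone 20 (not isolated)
Conditions: BH3·THF, THF, 0 °C → rt; MeOH; then TsOH (cat.), CH2Cl2, rt
Reagents that add atoms: none
Why: Chemoselective borane reduction of the free carboxylic acid, then acid-catalysed translactonisation with loss of acetone, gives the α-hydroxy lactone with the malic stereocentre intact.

Step 14
Reactants: 21 (3S)-3-hydroxyoxolan-2-one
Product: 22 (3S)-4-methylpentane-1,3,4-triol
Conditions: MeMgBr (3.5 equiv), THF, 0 °C → rt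
Reagents that add atoms: methylmagnesium bromide, C[Mg]Br
Why: Double Grignard addition to the lactone carbonyl builds the tertiary carbinol (C11) and frees the primary alcohol; the C10 carbinol centre (S) is untouched.

Step 15
Reactants: 22 (3S)-4-methylpentane-1,3,4-triol
Product: 23 2-[(4S)-2,2,5,5-tetramethyl-1,3-dioxolan-4-yl]ethan-1-ol
Conditions: Me2C(OMe)2, PPTS (cat.), acetone, rt
Reagents that add atoms: 2,2-dimethoxypropane, COC(C)(C)OC
Why: Thermodynamic acetonide formation prefers the five-membered dioxolane on the secondary/tertiary 1,2-diol (gem-dimethyl effect) over a 1,3-dioxane, leaving the primary alcohol free.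

Step 16
Reactants: 23 2-[(4S)-2,2,5,5-tetramethyl-1,3-dioxolan-4-yl]ethan-1-ol
Product: 24 2-[(4S)-2,2,5,5-tetramethyl-1,3-dioxolan-4-yl]acetaldehyde
Conditions: Dess–Martin periodinane, NaHCO3, CH2Cl2, 0 °C → rt
Reagents that add atoms: none
Why: Mild hypervalent-iodine oxidation gives the β-alkoxy aldehyde without β-elimination or acetonide loss; it is used at once.

**Fragment union**

Step 17
Reactants: 17 1-[(1R,2R,3R,4R,6S)-2-hydroxy-1-methyl-3-[(triethylsilyl)oxy]-7-oxabicyclo[4.1.0]heptan-4-yl]ethenyl trifluoromethanesulfonate; 24 2-[(4S)-2,2,5,5-tetramethyl-1,3-dioxolan-4-yl]acetaldehyde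
Product: 25 (1R,2R,3R,4S,6S)-4-{(3S)-3-hydroxy-4-[(4S)-2,2,5,5-tetramethyl-1,3-dioxolan-4-yl]but-1-en-2-yl}-1-methyl-3-[(triethylsilyl)oxy]-7-oxabicyclo[4.1.0]heptan-2-ol
Conditions: CrCl2 (4 equiv), NiCl2 (2 mol %), chiral sulfonamide–oxazoline ligand (4.4 equiv), Et3N, THF, rt
Reagents that add atoms: none
Why: Nozaki–Hiyama–Kishi coupling: the triflate adds oxidatively to zerovalent nickel, the alkenyl group passes to chromium and adds only to the aldehyde (free OH, epoxide and silyl ether are tolerated); the ligand antipode is chosen to give 8S, which is also the 1,3-anti sense favoured by the β-alkoxy aldehyde.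

**Branch C – angelate donor**

Step 18
Reactants: 26 (2Z)-2-bromobut-2-ene
Product: 28 (2Z)-2-methylbut-2-enoic acid (angelic acid), via butenyllithium 27 (not isolated)
Conditions: t-BuLi (2 equiv), Et2O, −78 °C; then CO2, −78 °C → rt; aq. HCl
Reagents that add atoms: carbon dioxide, O=C=O
Why: Bromine–lithium exchange and carboxylation both go with retention of alkene geometry, so the Z acid is obtained.

Step 19
Reactants: 28 (2Z)-2-methylbut-2-enoic acid; 29 2,4,6-trichlorobenzoyl chloride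
Product: 30 (2Z)-2-methylbut-2-enoic 2,4,6-trichlorobenzoic anhydride
Conditions: Et3N, toluene, rt; filtration
Reagents that add atoms: none
Why: Yamaguchi-type mixed-anhydride formation activates the acid without Z → E isomerisation.

**Endgame**

Step 20
Reactants: 25 (1R,2R,3R,4S,6S)-4-{(3S)-3-hydroxy-4-[(4S)-2,2,5,5-tetramethyl-1,3-dioxolan-4-yl]but-1-en-2-yl}-1-methyl-3-[(triethylsilyl)oxy]-7-oxabicyclo[4.1.0]heptan-2-ol; 30 (2Z)-2-methylbut-2-enoic 2,4,6-trichlorobenzoic anhydride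
Product: 31 (1S,2R,3R,4S,6S)-4-{(3S)-3-(angeloyloxy)-4-[(4S)-2,2,5,5-tetramethyl-1,3-dioxolan-4-yl]but-1-en-2-yl}-1-methyl-3-[(triethylsilyl)oxy]-7-oxabicyclo[4.1.0]heptan-2-yl angelate
Conditions: 30 (6 equiv), Et3N, toluene, 80 °C
Reagents that add atoms: none
Why: Yamaguchi-type acyl transfer: both secondary hydroxyls (C5 and C8) attack the unhindered angeloyl carbonyl of the mixed anhydride, and because no nucleophilic catalyst is present the Z geometry is kept; no stereocentre is touched.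

Step 21
Reactants: 31 (1S,2R,3R,4S,6S)-4-{(3S)-3-(angeloyloxy)-4-[(4S)-2,2,5,5-tetramethyl-1,3-dioxolan-4-yl]but-1-en-2-yl}-1-methyl-3-[(triethylsilyl)oxy]-7-oxabicyclo[4.1.0]heptan-2-yl angelate
Product: 32 (1S,2R,3R,4S,6S)-4-{(3S)-3-(angeloyloxy)-4-[(4S)-2,2,5,5-tetramethyl-1,3-dioxolan-4-yl]but-1-en-2-yl}-3-hydroxy-1-methyl-7-oxabicyclo[4.1.0]heptan-2-yl angelate
Conditions: HF·pyridine, pyridine, THF, 0 °C
Reagents that add atoms: none
Why: Buffered fluoride cleavage of the triethylsilyl ether frees the C6 hydroxyl without acyl migration and without opening the epoxide or the acetonide.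

Step 22
Reactants: 32 (1S,2R,3R,4S,6S)-4-{(3S)-3-(angeloyloxy)-4-[(4S)-2,2,5,5-tetramethyl-1,3-dioxolan-4-yl]but-1-en-2-yl}-3-hydroxy-1-methyl-7-oxabicyclo[4.1.0]heptan-2-yl angelate
Product: 33 (1S,2R,3R,4S,6S)-3-(acetyloxy)-4-{(3S)-3-(angeloyloxy)-4-[(4S)-2,2,5,5-tetramethyl-1,3-dioxolan-4-yl]but-1-en-2-yl}-1-methyl-7-oxabicyclo[4.1.0]heptan-2-yl angelate
Conditions: Ac2O, DMAP (cat.), pyridine, CH2Cl2, rt
Reagents that add atoms: acetic anhydride, CC(=O)OC(C)=O
Why: DMAP-catalysed acetylation of the only free hydroxyl (C6).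

Step 23
Reactants: 33 (1S,2R,3R,4S,6S)-3-(acetyloxy)-4-{(3S)-3-(angeloyloxy)-4-[(4S)-2,2,5,5-tetramethyl-1,3-dioxolan-4-yl]but-1-en-2-yl}-1-methyl-7-oxabicyclo[4.1.0]heptan-2-yl angelate
Product: 35 (1R,2R,3R,5S,6R)-6-(acetyloxy)-5-[(3S,5S)-3-(angeloyloxy)-5,6-dihydroxy-6-methylhept-1-en-2-yl]-3-chloro-2-hydroxy-2-methylcyclohexyl angelate (CNP0212201.1), via chlorohydrin acetonide 34 (not isolated)
Conditions: HCl (4 M in dioxane, 2 equiv), CH2Cl2, −20 → 0 °C; then H2O/THF, rt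
Reagents that add atoms: hydrogen chloride, Cl
Why: Acid-mediated epoxide opening: chloride attacks the secondary C3 with inversion in the trans-diaxial (Fürst–Plattner) sense, leaving the tertiary C4 hydroxyl cis to the C5 ester, and the aqueous acid then hydrolyses the acetonide.

**Compound list**

1 | butanal | CCCC=O | starting material
2 | 2-methylidenebutanal (2-ethylacrolein) | CCC(=C)C=O | intermediate
3 | (4R)-4-benzyl-1,3-oxazolidin-2-one | O=C1N[C@H](Cc2ccccc2)CO1 | starting material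
4 | pent-4-enoyl chloride | C=CCCC(Cl)=O | starting material
5 | lithium (4R)-4-benzyl-2-oxo-1,3-oxazolidin-3-ide | [Li]N1[C@H](Cc2ccccc2)COC1=O | intermediate
6 | (4R)-4-benzyl-3-(pent-4-enoyl)-1,3-oxazolidin-2-one | C=CCCC(=O)N1[C@H](Cc2ccccc2)COC1=O | intermediate
7 | (4R)-4-benzyl-3-{(1Z)-1-[(dibutylboranyl)oxy]penta-1,4-dien-1-yl}-1,3-oxazolidin-2-one | CCCCB(CCCC)O/C(=C\CC=C)N1[C@H](Cc2ccccc2)COC1=O | intermediate
8 | (4R)-4-benzyl-3-[(2R,3R)-3-hydroxy-4-methylidene-2-(prop-2-en-1-yl)hexanoyl]-1,3-oxazolidin-2-one | O=C(N1[C@H](Cc2ccccc2)COC1=O)[C@H](CC=C)[C@@H](O)C(=C)CC | intermediate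
9 | (2R,3R)-3-hydroxy-N-methoxy-N-methyl-4-methylidene-2-(prop-2-en-1-yl)hexanamide | CON(C)C(=O)[C@H](CC=C)[C@@H](O)C(=C)CC | intermediate
10 | (2R,3R)-N-methoxy-N-methyl-4-methylidene-2-(prop-2-en-1-yl)-3-[(triethylsilyl)oxy]hexanamide | CON(C)C(=O)[C@H](CC=C)[C@@H](O[Si](CC)(CC)CC)C(=C)CC | intermediate
11 | (3R,4R)-5-methylidene-3-(prop-2-en-1-yl)-4-[(triethylsilyl)oxy]heptan-2-one | CC(=O)[C@H](CC=C)[C@@H](O[Si](CC)(CC)CC)C(=C)CC | intermediate
12 | potassium (3R,4R)-5-methylidene-3-(prop-2-en-1-yl)-4-[(triethylsilyl)oxy]hept-1-en-2-olate | [K]OC(=C)[C@H](CC=C)[C@@H](O[Si](CC)(CC)CC)C(=C)CC | intermediate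
13 | (3R,4R)-5-methylidene-3-(prop-2-en-1-yl)-4-[(triethylsilyl)oxy]hept-1-en-2-yl trifluoromethanesulfonate | C=C(OS(=O)(=O)C(F)(F)F)[C@H](CC=C)[C@@H](O[Si](CC)(CC)CC)C(=C)CC | intermediate
14 | (3R,4R)-5-oxo-3-(2-oxoethyl)-4-[(triethylsilyl)oxy]hept-1-en-2-yl trifluoromethanesulfonate | C=C(OS(=O)(=O)C(F)(F)F)[C@H](CC=O)[C@@H](O[Si](CC)(CC)CC)C(=O)CC | intermediate
15 | 1-[(1R,2R)-4-methyl-3-oxo-2-[(triethylsilyl)oxy]cyclohex-4-en-1-yl]ethenyl trifluoromethanesulfonate | C=C(OS(=O)(=O)C(F)(F)F)[C@@H]1CC=C(C)C(=O)[C@@H]1O[Si](CC)(CC)CC | intermediate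
16 | 1-[(1R,2R,3S)-3-hydroxy-4-methyl-2-[(triethylsilyl)oxy]cyclohex-4-en-1-yl]ethenyl trifluoromethanesulfonate | C=C(OS(=O)(=O)C(F)(F)F)[C@@H]1CC=C(C)[C@H](O)[C@@H]1O[Si](CC)(CC)CC | intermediate
17 | 1-[(1R,2R,3R,4R,6S)-2-hydroxy-1-methyl-3-[(triethylsilyl)oxy]-7-oxabicyclo[4.1.0]heptan-4-yl]ethenyl trifluoromethanesulfonate | C=C(OS(=O)(=O)C(F)(F)F)[C@@H]1C[C@@H]2O[C@]2(C)[C@H](O)[C@@H]1O[Si](CC)(CC)CC | intermediate
18 | (2S)-2-hydroxybutanedioic acid (L-malic acid) | OC(=O)C[C@H](O)C(=O)O | starting material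
19 | 2-[(4S)-2,2-dimethyl-5-oxo-1,3-dioxolan-4-yl]acetic acid | OC(=O)C[C@@H]1OC(C)(C)OC1=O | intermediate
20 | (5S)-5-(2-hydroxyethyl)-2,2-dimethyl-1,3-dioxolan-4-one | OCC[C@@H]1OC(C)(C)OC1=O | intermediate
21 | (3S)-3-hydroxyoxolan-2-one | O=C1OCC[C@@H]1O | intermediate
22 | (3S)-4-methylpentane-1,3,4-triol | OCC[C@H](O)C(C)(C)O | intermediate
23 | 2-[(4S)-2,2,5,5-tetramethyl-1,3-dioxolan-4-yl]ethan-1-ol | OCC[C@@H]1OC(C)(C)OC1(C)C | intermediate
24 | 2-[(4S)-2,2,5,5-tetramethyl-1,3-dioxolan-4-yl]acetaldehyde | O=CC[C@@H]1OC(C)(C)OC1(C)C | intermediate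
25 | (1R,2R,3R,4S,6S)-4-{(3S)-3-hydroxy-4-[(4S)-2,2,5,5-tetramethyl-1,3-dioxolan-4-yl]but-1-en-2-yl}-1-methyl-3-[(triethylsilyl)oxy]-7-oxabicyclo[4.1.0]heptan-2-ol | C=C([C@H](C[C@@H]3OC(C)(C)OC3(C)C)O)[C@@H]1C[C@@H]2O[C@]2(C)[C@H](O)[C@@H]1O[Si](CC)(CC)CC | intermediate
26 | (2Z)-2-bromobut-2-ene | C/C=C(\Br)C | starting material
27 | (2E)-but-2-en-2-yllithium (Li cis to the C4 methyl) | C/C=C(\[Li])C | intermediate
28 | (2Z)-2-methylbut-2-enoic acid (angelic acid) | C/C=C(/C)C(=O)O | intermediate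
29 | 2,4,6-trichlorobenzoyl chloride | O=C(Cl)c1c(Cl)cc(Cl)cc1Cl | starting material
30 | (2Z)-2-methylbut-2-enoic 2,4,6-trichlorobenzoic anhydride | C/C=C(/C)C(=O)OC(=O)c1c(Cl)cc(Cl)cc1Cl | intermediate
31 | (1S,2R,3R,4S,6S)-1-methyl-4-{(3S)-3-{[(2Z)-2-methylbut-2-enoyl]oxy}-4-[(4S)-2,2,5,5-tetramethyl-1,3-dioxolan-4-yl]but-1-en-2-yl}-3-[(triethylsilyl)oxy]-7-oxabicyclo[4.1.0]heptan-2-yl (2Z)-2-methylbut-2-enoate | C=C([C@H](C[C@@H]3OC(C)(C)OC3(C)C)OC(=O)/C(C)=C\C)[C@@H]1C[C@@H]2O[C@]2(C)[C@H](OC(=O)/C(C)=C\C)[C@@H]1O[Si](CC)(CC)CC | intermediate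
32 | (1S,2R,3R,4S,6S)-3-hydroxy-1-methyl-4-{(3S)-3-{[(2Z)-2-methylbut-2-enoyl]oxy}-4-[(4S)-2,2,5,5-tetramethyl-1,3-dioxolan-4-yl]but-1-en-2-yl}-7-oxabicyclo[4.1.0]heptan-2-yl (2Z)-2-methylbut-2-enoate | C=C([C@H](C[C@@H]3OC(C)(C)OC3(C)C)OC(=O)/C(C)=C\C)[C@@H]1C[C@@H]2O[C@]2(C)[C@H](OC(=O)/C(C)=C\C)[C@@H]1O | intermediate
33 | (1S,2R,3R,4S,6S)-3-(acetyloxy)-1-methyl-4-{(3S)-3-{[(2Z)-2-methylbut-2-enoyl]oxy}-4-[(4S)-2,2,5,5-tetramethyl-1,3-dioxolan-4-yl]but-1-en-2-yl}-7-oxabicyclo[4.1.0]heptan-2-yl (2Z)-2-methylbut-2-enoate | C=C([C@H](C[C@@H]3OC(C)(C)OC3(C)C)OC(=O)/C(C)=C\C)[C@@H]1C[C@@H]2O[C@]2(C)[C@H](OC(=O)/C(C)=C\C)[C@@H]1OC(C)=O | intermediate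
34 | (1R,2R,3R,5S,6R)-6-(acetyloxy)-3-chloro-2-hydroxy-2-methyl-5-{(3S)-3-{[(2Z)-2-methylbut-2-enoyl]oxy}-4-[(4S)-2,2,5,5-tetramethyl-1,3-dioxolan-4-yl]but-1-en-2-yl}cyclohexyl (2Z)-2-methylbut-2-enoate | C=C([C@H](C[C@@H]3OC(C)(C)OC3(C)C)OC(=O)/C(C)=C\C)[C@@H]1C[C@@H](Cl)[C@](C)(O)[C@H](OC(=O)/C(C)=C\C)[C@@H]1OC(C)=O | intermediate
35 | (1R,2R,3R,5S,6R)-6-(acetyloxy)-3-chloro-5-[(3S,5S)-5,6-dihydroxy-6-methyl-3-{[(2Z)-2-methylbut-2-enoyl]oxy}hept-1-en-2-yl]-2-hydroxy-2-methylcyclohexyl (2Z)-2-methylbut-2-enoate (CNP0212201.1) | C=C([C@H](C[C@H](O)C(C)(C)O)OC(=O)/C(C)=C\C)[C@@H]1C[C@@H](Cl)[C@](C)(O)[C@H](OC(=O)/C(C)=C\C)[C@@H]1OC(C)=O | target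

**Step count and risk**

Total step count: 23.
Longest linear sequence: 15 steps (steps 2–11, 17, 20–23; the path through step 1 is equally long). The side-chain branch (steps 12–16), the angelate branch (steps 18–19) and step 1 run in parallel.

The three steps most likely to fail:

1. Step 9 (aldol condensation). The risk is slow closure or epimerisation of the α-silyloxy ketone centre C6 under reversible enolisation. Fallback, from 14 back to 15: the ethyl ketone of 14 is enolised regioselectively with (c-C6H11)2BCl/Et3N in Et2O at −78 °C, and the boron enolate adds intramolecularly to the aldehyde. After oxidative work-up this gives the β-hydroxy ketone F1 (a mixture at the two new centres, both of which disappear later). MsCl/Et3N converts it into the mesylate F2, and DBU-induced elimination of F2 returns enone 15. The kinetically formed boron enolate is never equilibrated towards C6.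

2. Step 17 (Nozaki–Hiyama–Kishi coupling). The risks are poor control of the new C8 carbinol and a sluggish reaction of the hindered triflate. Fallback, from 17 and 24 back to 25: ligand-free coupling (CrCl2, NiCl2 cat., DMSO, rt) gives 25 together with its C8 epimer F3. The unseparated mixture is oxidised with MnO2, which touches only the allylic C8 alcohol, to the α-methylene ketone F4. F4 is reduced at once with (R)-2-methyl-CBS-oxazaborolidine/catecholborane (toluene, −78 °C) to 25, the reagent setting 8S with the alkenyl group as the large substituent.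

3. Step 23 (HCl opening of the epoxide on the fully acylated substrate). The risks are attack at C4, hydrolysis to a diol, or loss of an ester. Fallback, from 25 back to 34: the epoxide is opened while the C5 hydroxyl is still free, with Ti(OiPr)4/Et2NH2Cl in CH2Cl2 at rt; chelation between the C5 alkoxide and the epoxide oxygen steers chloride to C3 and gives the chlorohydrin triol F5. Angeloylation with 30 as in step 20 gives the bis-angelate F6 (the tertiary C4 hydroxyl does not react), HF·pyridine gives the C6 alcohol F7, and Ac2O/DMAP gives 34, now isolated. 34 is hydrolysed to 35 with AcOH/H2O (4:1, 40 °C).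

Further compounds
F1 | step 9 | 1-[(1R,2R)-5-hydroxy-4-methyl-3-oxo-2-[(triethylsilyl)oxy]cyclohexyl]ethenyl trifluoromethanesulfonate | C=C(OS(=O)(=O)C(F)(F)F)[C@@H]1CC(O)C(C)C(=O)[C@@H]1O[Si](CC)(CC)CC
F2 | step 9 | 1-[(1R,2R)-5-(methanesulfonyloxy)-4-methyl-3-oxo-2-[(triethylsilyl)oxy]cyclohexyl]ethenyl trifluoromethanesulfonate | C=C(OS(=O)(=O)C(F)(F)F)[C@@H]1CC(OS(C)(=O)=O)C(C)C(=O)[C@@H]1O[Si](CC)(CC)CC
F3 | step 17 | (1R,2R,3R,4S,6S)-4-{(3R)-3-hydroxy-4-[(4S)-2,2,5,5-tetramethyl-1,3-dioxolan-4-yl]but-1-en-2-yl}-1-methyl-3-[(triethylsilyl)oxy]-7-oxabicyclo[4.1.0]heptan-2-ol | C=C([C@@H](C[C@@H]3OC(C)(C)OC3(C)C)O)[C@@H]1C[C@@H]2O[C@]2(C)[C@H](O)[C@@H]1O[Si](CC)(CC)CC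
F4 | step 17 | 3-[(1R,2R,3R,4S,6S)-2-hydroxy-1-methyl-3-[(triethylsilyl)oxy]-7-oxabicyclo[4.1.0]heptan-4-yl]-1-[(4S)-2,2,5,5-tetramethyl-1,3-dioxolan-4-yl]but-3-en-2-one | C=C(C(=O)C[C@@H]3OC(C)(C)OC3(C)C)[C@@H]1C[C@@H]2O[C@]2(C)[C@H](O)[C@@H]1O[Si](CC)(CC)CC
F5 | step 23 | (1R,2R,3R,4S,6R)-6-chloro-4-{(3S)-3-hydroxy-4-[(4S)-2,2,5,5-tetramethyl-1,3-dioxolan-4-yl]but-1-en-2-yl}-1-methyl-3-[(triethylsilyl)oxy]cyclohexane-1,2-diol | C=C([C@H](C[C@@H]3OC(C)(C)OC3(C)C)O)[C@@H]1C[C@@H](Cl)[C@](C)(O)[C@H](O)[C@@H]1O[Si](CC)(CC)CC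
F6 | step 23 | (1R,2R,3R,5S,6R)-3-chloro-2-hydroxy-2-methyl-5-{(3S)-3-{[(2Z)-2-methylbut-2-enoyl]oxy}-4-[(4S)-2,2,5,5-tetramethyl-1,3-dioxolan-4-yl]but-1-en-2-yl}-6-[(triethylsilyl)oxy]cyclohexyl (2Z)-2-methylbut-2-enoate | C=C([C@H](C[C@@H]3OC(C)(C)OC3(C)C)OC(=O)/C(C)=C\C)[C@@H]1C[C@@H](Cl)[C@](C)(O)[C@H](OC(=O)/C(C)=C\C)[C@@H]1O[Si](CC)(CC)CC
F7 | step 23 | (1R,2R,3R,5S,6R)-3-chloro-2,6-dihydroxy-2-methyl-5-{(3S)-3-{[(2Z)-2-methylbut-2-enoyl]oxy}-4-[(4S)-2,2,5,5-tetramethyl-1,3-dioxolan-4-yl]but-1-en-2-yl}cyclohexyl (2Z)-2-methylbut-2-enoate | C=C([C@H](C[C@@H]3OC(C)(C)OC3(C)C)OC(=O)/C(C)=C\C)[C@@H]1C[C@@H](Cl)[C@](C)(O)[C@H](OC(=O)/C(C)=C\C)[C@@H]1O
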